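**Retrosynthetic overview**
1. The target is reached from 5,7-di-O-benzyl-4'-O-silyl hispidulin by desilylation, sulfation of the freed 4'-phenol and hydrogenolysis of the two benzyl ethers.
2. The plan rests on ring C (O1, C2, C3, C4, C4a, C8a): C3 is its only CH and lies between the C4 ketone and C2, while C2 carries O1 and ring B and so has the oxidation level of an aryl ester carbonyl carbon. The C2=C3 bond is therefore cut back to an ester carbonyl (C2) and a phosphorus ylide carbon (C3) on the C4 ketone.
3. The ylide ester comes from a ring A (2-hydroxyaroyl)methylenetriphenylphosphorane and 4-silyloxybenzoyl chloride (ring B, from 4-hydroxybenzoic acid).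
4. The hydroxy ylide comes from symmetric 3,5-bis(benzyloxy)-4-methoxyphenol by MOM-directed ortho-lithiation, chloroacetylation with a Weinreb amide and PPh3. The phenol comes from methyl 4-O-methylgallate by benzylation, reduction, oxidation and Baeyer–Villiger oxidation.
5. Ring order: rings A and B are bought as benzenoid starting materials; ring C is the only ring formed, in the key step.

Key step: step 12

Assumption: the target is drawn as the neutral aryl hydrogen sulfate, so the sulfate is carried as its sodium salt and protonated only in the last operation; the free acid should be kept cold because aryl hydrogen sulfates hydrolyse on standing.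

**Route**

Step 1
Reactants: 1 methyl 3,5-dihydroxy-4-methoxybenzoate; 2 benzyl bromide
Product: 3 methyl 3,5-bis(benzyloxy)-4-methoxybenzoate
Conditions: BnBr (2.3 equiv), K2CO3, DMF, 60 °C
Reagents that add atoms: benzyl bromide 2, BrCc1ccccc1
Why: Williamson ether synthesis on the two equivalent phenols, with the methyl ester inert to carbonate in DMF.

Step 2
Reactants: 3 methyl 3,5-bis(benzyloxy)-4-methoxybenzoate
Product: 4 [3,5-bis(benzyloxy)-4-methoxyphenyl]methanol
Conditions: LiAlH4, THF, 0 °C to rt; then H2O, 15% aq NaOH, H2O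
Reagents that add atoms: none
Why: Hydride reduction of the ester to the primary benzylic alcohol, which leaves the aryl ethers untouched.

Step 3
Reactants: 4 [3,5-bis(benzyloxy)-4-methoxyphenyl]methanol
Product: 5 3,5-bis(benzyloxy)-4-methoxybenzaldehyde
Conditions: activated MnO2 (excess), CH2Cl2, rt
Reagents that add atoms: none
Why: MnO2 oxidises benzylic alcohols selectively to the aldehyde without over-oxidation.

Step 4
Reactants: 5 3,5-bis(benzyloxy)-4-methoxybenzaldehyde; 6 3-chloroperbenzoic acid
Product: 8 3,5-bis(benzyloxy)-4-methoxyphenol, via aryl formate 7 (not isolated)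
Conditions: mCPBA (1.2 equiv), CH2Cl2, 0 °C to rt; aq Na2SO3 wash; then K2CO3 (0.2 equiv), MeOH, rt
Reagents that add atoms: 3-chloroperbenzoic acid 6, O=C(OO)c1cccc(Cl)c1
Why: Baeyer–Villiger (Dakin-type) oxidation, in which the electron-rich aryl group migrates to oxygen in the peracid adduct in preference to hydride, the formate is methanolysed under mild base, and the oxygen so introduced is the one that becomes O1.

Step 5
Reactants: 8 3,5-bis(benzyloxy)-4-methoxyphenol; 9 chloromethyl methyl ether
Product: 10 1,3-bis(benzyloxy)-2-methoxy-5-(methoxymethoxy)benzene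
Conditions: NaH (1.2 equiv), DMF, 0 °C; MOMCl (1.2 equiv), 0 °C to rt
Reagents that add atoms: chloromethyl methyl ether 9, COCCl
Why: O-alkylation of the sodium phenoxide gives the MOM acetal, which masks the phenol and serves as the directing group for the next step.

Step 6
Reactants: 10 1,3-bis(benzyloxy)-2-methoxy-5-(methoxymethoxy)benzene; 11 2-chloro-N-methoxy-N-methylacetamide
Product: 14 1-[2,4-bis(benzyloxy)-3-methoxy-6-(methoxymethoxy)phenyl]-2-chloroethan-1-one, via aryllithium 12 (not isolated), via lithium hemiaminal adduct 13 (not isolated)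
Conditions: n-BuLi (1.15 equiv), THF, −20 to 0 °C; cannulate into 11 (1.3 equiv), THF, −78 °C; AcOH (1.2 equiv), −78 °C
Reagents that add atoms: 2-chloro-N-methoxy-N-methylacetamide 11, CON(C)C(=O)CCl
Why: Directed ortho-metalation followed by Weinreb ketone synthesis: the two ring CH positions of 10 are equivalent by symmetry and each is flanked by OMOM and OBn, so n-BuLi should remove this doubly activated proton faster than a benzylic one, and the aryllithium adds to the amide to give a chelated adduct that releases the ketone only on quench, which brings in C4 and C3 with the leaving group already on C3 and spares the electron-rich ring any electrophilic halogenation.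

Step 7
Reactants: 14 1-[2,4-bis(benzyloxy)-3-methoxy-6-(methoxymethoxy)phenyl]-2-chloroethan-1-one; 15 triphenylphosphine
Product: 16 {2-[2,4-bis(benzyloxy)-3-methoxy-6-(methoxymethoxy)phenyl]-2-oxoethyl}triphenylphosphonium chloride
Conditions: PPh3 (1.2 equiv), NaI (0.1 equiv), MeCN, 70 °C; precipitate with Et2O
Reagents that add atoms: triphenylphosphine 15, c1ccc(P(c2ccccc2)c2ccccc2)cc1
Why: SN2 displacement of the activated alpha-chloride by PPh3 (iodide catalysis) gives the phosphonium salt, while the MOM group keeps the phenol from closing onto C3 to a benzofuran-3-one.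

Step 8
Reactants: 16 {2-[2,4-bis(benzyloxy)-3-methoxy-6-(methoxymethoxy)phenyl]-2-oxoethyl}triphenylphosphonium chloride
Product: 18 1-[2,4-bis(benzyloxy)-6-hydroxy-3-methoxyphenyl]-2-(triphenyl-lambda5-phosphanylidene)ethan-1-one, via hydroxyphosphonium chloride 17 (not isolated)
Conditions: HCl (0.3 equiv), MeOH, 45 °C; then aq Na2CO3, CH2Cl2, rt
Reagents that add atoms: none
Why: Acid-catalysed methanolysis of the MOM acetal frees the phenol while C3 is still a phosphonium salt, and carbonate then removes the acidic P–CH2–C=O proton to give the acyl-stabilised ylide, whose hydrogen-bonded phenol stays protonated.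

Step 9
Reactants: 19 4-hydroxybenzoic acid; 20 tert-butyl(chloro)dimethylsilane
Product: 21 tert-butyldimethylsilyl 4-[(tert-butyldimethylsilyl)oxy]benzoate
Conditions: TBSCl (2.3 equiv), imidazole (4.6 equiv), DMF, rt
Reagents that add atoms: tert-butyl(chloro)dimethylsilane 20, CC(C)(C)[Si](C)(C)Cl
Why: Imidazole-promoted silylation converts both the phenol and the carboxylic acid into their silyl derivatives.

Step 10
Reactants: 21 tert-butyldimethylsilyl 4-[(tert-butyldimethylsilyl)oxy]benzoate; 22 oxalyl chloride
Product: 23 4-[(tert-butyldimethylsilyl)oxy]benzoyl chloride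
Conditions: (COCl)2 (1.2 equiv), DMF (cat.), CH2Cl2, 0 °C to rt; volatiles including TBSCl removed in vacuo, used crude
Reagents that add atoms: oxalyl chloride 22, O=C(Cl)C(=O)Cl
Why: Silyl esters are converted into acid chlorides by oxalyl chloride and catalytic DMF (chloroiminium activation) under neutral conditions, the ester silicon leaving as TBSCl with no HCl formed, so the aryl silyl ether should survive.

Step 11
Reactants: 18 1-[2,4-bis(benzyloxy)-6-hydroxy-3-methoxyphenyl]-2-(triphenyl-lambda5-phosphanylidene)ethan-1-one; 23 4-[(tert-butyldimethylsilyl)oxy]benzoyl chloride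
Product: 24 3,5-bis(benzyloxy)-4-methoxy-2-[2-(triphenyl-lambda5-phosphanylidene)acetyl]phenyl 4-[(tert-butyldimethylsilyl)oxy]benzoate
Conditions: 23 (1.2 equiv), pyridine (3 equiv), CH2Cl2, 0 °C to rt
Reagents that add atoms: 4-[(tert-butyldimethylsilyl)oxy]benzoyl chloride 23, O=C(Cl)c1ccc(O[Si](C)(C)C(C)(C)C)cc1
Why: Pyridine-mediated O-acylation of the phenol by the acid chloride should be much faster than acylation of the ylide carbon, which is delocalised into its ketone and shielded by PPh3 and the 2,6-disubstituted aryl group.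

Step 12
Reactants: 24 3,5-bis(benzyloxy)-4-methoxy-2-[2-(triphenyl-lambda5-phosphanylidene)acetyl]phenyl 4-[(tert-butyldimethylsilyl)oxy]benzoate
Product: 25 5,7-bis(benzyloxy)-2-{4-[(tert-butyldimethylsilyl)oxy]phenyl}-6-methoxy-4H-chromen-4-one
Conditions: toluene (0.02 M), reflux, argon
Reagents that add atoms: none
Why: On heating, the acyl-stabilised ylide carbon (future C3) adds to the carbonyl carbon of the neighbouring aryl benzoate (future C2), and the resulting P–C–C–O array collapses with loss of Ph3PO to the C2=C3 double bond, an intramolecular Wittig olefination of an ester carbonyl. The closest known reaction type is the chromone and flavone synthesis by thermal cyclisation of O-acyl (2-hydroxybenzoyl)methylenetriphenylphosphoranes. Ring C is closed as a six-membered ring by a 6-exo-trig addition of C3 to the ester C=O, and the elimination then places the new double bond inside the ring. No stereocentre is formed. The step needs chemoselectivity for the ester carbonyl over the ylide's own enolate-like ketone and over acyl transfer, and the ortho arrangement on ring A secures it: only the ester carbonyl can be reached through a six-membered transition state, and it is an activated aryl ester held beside the ylide. Because no base, acid, 1,3-diketone or oxidant is involved, the benzyl and silyl ethers should survive and O1 stays on C8a, so the 6-methoxy pattern cannot scramble to the 8-methoxy isomer.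

Step 13
Reactants: 25 5,7-bis(benzyloxy)-2-{4-[(tert-butyldimethylsilyl)oxy]phenyl}-6-methoxy-4H-chromen-4-one
Product: 26 5,7-bis(benzyloxy)-2-(4-hydroxyphenyl)-6-methoxy-4H-chromen-4-one
Conditions: Bu4NF (1.1 equiv), AcOH (1.1 equiv), THF, 0 °C
Reagents that add atoms: none
Why: Fluoride-induced cleavage of the aryl silyl ether, buffered by acetic acid so that the phenoxide is protonated at once, with benzyl ethers and the chromone inert.

Step 14
Reactants: 26 5,7-bis(benzyloxy)-2-(4-hydroxyphenyl)-6-methoxy-4H-chromen-4-one; 27 sulfur trioxide pyridine complex; 28 sodium hydrogen carbonate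
Product: 30 sodium 4-[5,7-bis(benzyloxy)-6-methoxy-4-oxo-4H-chromen-2-yl]phenyl sulfate, via pyridinium sulfate 29 (not isolated)
Conditions: SO3·pyridine (4 equiv), pyridine, 40 °C; then aq NaHCO3; reversed-phase (C18) purification
Reagents that add atoms: sulfur trioxide pyridine complex 27, [O-]S(=O)(=O)[n+]1ccccc1; sodium hydrogen carbonate 28 (NaHCO3), [Na+].OC([O-])=O
Why: O-sulfation of a phenol by sulfur trioxide transfer from SO3·pyridine at the only free hydroxyl group, with the bicarbonate work-up exchanging pyridinium for sodium so that no catalyst poison enters the last step.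

Step 15
Reactants: 30 sodium 4-[5,7-bis(benzyloxy)-6-methoxy-4-oxo-4H-chromen-2-yl]phenyl sulfate
Product: 32 4-(5,7-dihydroxy-6-methoxy-4-oxo-4H-chromen-2-yl)phenyl hydrogen sulfate (hispidulin 4'-sulfate), via sodium hispidulin 4'-sulfate 31 (not isolated)
Conditions: H2 (1 atm), 10% Pd/C, MeOH/THF/H2O, rt; filter; then aq HCl (1.0 equiv), 0 °C, C18 desalting, freeze-drying
Reagents that add atoms: none
Why: Catalytic hydrogenolysis of the two aryl benzyl ethers over Pd/C under neutral conditions should leave the aryl sulfate anion and the conjugated C2=C3 bond of the chromone untouched, and one equivalent of cold HCl then gives the hydrogen sulfate as drawn.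

**Compound list**
1 | methyl 3,5-dihydroxy-4-methoxybenzoate | COC(=O)c1cc(O)c(OC)c(O)c1 | starting material
2 | benzyl bromide | BrCc1ccccc1 | starting material
3 | methyl 3,5-bis(benzyloxy)-4-methoxybenzoate | COC(=O)c1cc(OCc2ccccc2)c(OC)c(OCc2ccccc2)c1 | intermediate
4 | [3,5-bis(benzyloxy)-4-methoxyphenyl]methanol | OCc1cc(OCc2ccccc2)c(OC)c(OCc2ccccc2)c1 | intermediate
5 | 3,5-bis(benzyloxy)-4-methoxybenzaldehyde | O=Cc1cc(OCc2ccccc2)c(OC)c(OCc2ccccc2)c1 | intermediate
6 | 3-chloroperbenzoic acid (mCPBA) | O=C(OO)c1cccc(Cl)c1 | starting material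
7 | 3,5-bis(benzyloxy)-4-methoxyphenyl formate | O=COc1cc(OCc2ccccc2)c(OC)c(OCc2ccccc2)c1 | intermediate
8 | 3,5-bis(benzyloxy)-4-methoxyphenol | Oc1cc(OCc2ccccc2)c(OC)c(OCc2ccccc2)c1 | intermediate
9 | chloromethyl methyl ether | COCCl | starting material
10 | 1,3-bis(benzyloxy)-2-methoxy-5-(methoxymethoxy)benzene | COCOc1cc(OCc2ccccc2)c(OC)c(OCc2ccccc2)c1 | intermediate
11 | 2-chloro-N-methoxy-N-methylacetamide | CON(C)C(=O)CCl | starting material
12 | [2,4-bis(benzyloxy)-3-methoxy-6-(methoxymethoxy)phenyl]lithium | [Li]c1c(OCOC)cc(OCc2ccccc2)c(OC)c1OCc1ccccc1 | intermediate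
13 | lithium 1-[2,4-bis(benzyloxy)-3-methoxy-6-(methoxymethoxy)phenyl]-2-chloro-1-[methoxy(methyl)amino]ethan-1-olate (racemic) | [Li]OC(CCl)(N(C)OC)c1c(OCOC)cc(OCc2ccccc2)c(OC)c1OCc1ccccc1 | intermediate
14 | 1-[2,4-bis(benzyloxy)-3-methoxy-6-(methoxymethoxy)phenyl]-2-chloroethan-1-one | O=C(CCl)c1c(OCOC)cc(OCc2ccccc2)c(OC)c1OCc1ccccc1 | intermediate
15 | triphenylphosphine | c1ccc(P(c2ccccc2)c2ccccc2)cc1 | starting material
16 | {2-[2,4-bis(benzyloxy)-3-methoxy-6-(methoxymethoxy)phenyl]-2-oxoethyl}triphenylphosphonium chloride | O=C(C[P+](c1ccccc1)(c1ccccc1)c1ccccc1)c1c(OCOC)cc(OCc2ccccc2)c(OC)c1OCc1ccccc1.[Cl-] | intermediate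
17 | {2-[2,4-bis(benzyloxy)-6-hydroxy-3-methoxyphenyl]-2-oxoethyl}triphenylphosphonium chloride | O=C(C[P+](c1ccccc1)(c1ccccc1)c1ccccc1)c1c(O)cc(OCc2ccccc2)c(OC)c1OCc1ccccc1.[Cl-] | intermediate
18 | 1-[2,4-bis(benzyloxy)-6-hydroxy-3-methoxyphenyl]-2-(triphenyl-lambda5-phosphanylidene)ethan-1-one | O=C(C=P(c1ccccc1)(c1ccccc1)c1ccccc1)c1c(O)cc(OCc2ccccc2)c(OC)c1OCc1ccccc1 | intermediate
19 | 4-hydroxybenzoic acid | O=C(O)c1ccc(O)cc1 | starting material
20 | tert-butyl(chloro)dimethylsilane (TBSCl) | CC(C)(C)[Si](C)(C)Cl | starting material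
21 | tert-butyldimethylsilyl 4-[(tert-butyldimethylsilyl)oxy]benzoate | CC(C)(C)[Si](C)(C)OC(=O)c1ccc(O[Si](C)(C)C(C)(C)C)cc1 | intermediate
22 | oxalyl chloride | O=C(Cl)C(=O)Cl | starting material
23 | 4-[(tert-butyldimethylsilyl)oxy]benzoyl chloride | O=C(Cl)c1ccc(O[Si](C)(C)C(C)(C)C)cc1 | intermediate
24 | 3,5-bis(benzyloxy)-4-methoxy-2-[2-(triphenyl-lambda5-phosphanylidene)acetyl]phenyl 4-[(tert-butyldimethylsilyl)oxy]benzoate | O=C(C=P(c1ccccc1)(c1ccccc1)c1ccccc1)c1c(OC(=O)c2ccc(O[Si](C)(C)C(C)(C)C)cc2)cc(OCc2ccccc2)c(OC)c1OCc1ccccc1 | intermediate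
25 | 5,7-bis(benzyloxy)-2-{4-[(tert-butyldimethylsilyl)oxy]phenyl}-6-methoxy-4H-chromen-4-one | COc1c(OCc2ccccc2)cc2oc(-c3ccc(O[Si](C)(C)C(C)(C)C)cc3)cc(=O)c2c1OCc1ccccc1 | intermediate
26 | 5,7-bis(benzyloxy)-2-(4-hydroxyphenyl)-6-methoxy-4H-chromen-4-one | COc1c(OCc2ccccc2)cc2oc(-c3ccc(O)cc3)cc(=O)c2c1OCc1ccccc1 | intermediate
27 | sulfur trioxide pyridine complex | [O-]S(=O)(=O)[n+]1ccccc1 | starting material
28 | sodium hydrogen carbonate (NaHCO3) | [Na+].OC([O-])=O | starting material
29 | pyridinium 4-[5,7-bis(benzyloxy)-6-methoxy-4-oxo-4H-chromen-2-yl]phenyl sulfate | COc1c(OCc2ccccc2)cc2oc(-c3ccc(OS(=O)(=O)[O-])cc3)cc(=O)c2c1OCc1ccccc1.c1cc[nH+]cc1 | intermediate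
30 | sodium 4-[5,7-bis(benzyloxy)-6-methoxy-4-oxo-4H-chromen-2-yl]phenyl sulfate | COc1c(OCc2ccccc2)cc2oc(-c3ccc(OS(=O)(=O)[O-])cc3)cc(=O)c2c1OCc1ccccc1.[Na+] | intermediate
31 | sodium 4-(5,7-dihydroxy-6-methoxy-4-oxo-4H-chromen-2-yl)phenyl sulfate | COc1c(O)cc2oc(-c3ccc(OS(=O)(=O)[O-])cc3)cc(=O)c2c1O.[Na+] | intermediate
32 | 4-(5,7-dihydroxy-6-methoxy-4-oxo-4H-chromen-2-yl)phenyl hydrogen sulfate (hispidulin 4'-sulfate) | COc1c(O)cc2oc(-c3ccc(OS(=O)(=O)O)cc3)cc(=O)c2c1O | target

**Step count**
Total: 15 steps. Longest linear sequence: 13 steps (steps 1–8 and 11–15); steps 9–10 form the side branch to acid chloride 23.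

**Steps most likely to fail**

Step 12. The para-silyloxy group makes the benzoate carbonyl electron-rich, so addition of the stabilised ylide may be slow. At the temperatures then needed, the aroyl group may migrate from oxygen to the ylide carbon instead of Ph3PO being lost. The fallback sets out from hydroxy ylide 18 and keeps C3 as the ylide carbon but closes ring C at O1–C2. Intermolecular Wittig olefination of 4-[(tert-butyldimethylsilyl)oxy]benzaldehyde by 18 in refluxing toluene should give (2E)-1-[2,4-bis(benzyloxy)-6-hydroxy-3-methoxyphenyl]-3-{4-[(tert-butyldimethylsilyl)oxy]phenyl}prop-2-en-1-one F1. Oxidative cyclisation of this 2'-hydroxychalcone with catalytic I2 in DMSO at 110 °C should then return the route at flavone 25. Only the free 2'-hydroxyl can cyclise, so the substitution pattern is kept, and any material that loses the silyl group there is already 26.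

Step 6. The hindered aryllithium may take a proton from the alpha-CH2 of the chloro amide instead of adding to its carbonyl, or a benzylic position of a benzyl ether may be lithiated and rearrange. The fallback sets out from phenol 8 and uses electrophilic acylation in place of organometallic chemistry. A Hoesch reaction with chloroacetonitrile (ZnCl2, HCl gas, Et2O, 0 °C) at the only free, symmetry-equivalent ring position should give 1-[2,4-bis(benzyloxy)-6-hydroxy-3-methoxyphenyl]-2-chloroethan-1-iminium chloride F2. Hydrolysis in warm water gives 1-[2,4-bis(benzyloxy)-6-hydroxy-3-methoxyphenyl]-2-chloroethan-1-one F3. Treatment with PPh3 in MeCN without base then returns the route at hydroxyphosphonium chloride 17, which is converted into 18 with aq Na2CO3 as in step 8.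

Step 14. Sulfation may stay incomplete, the ionic monoester may be hard to free from excess reagent, it may hydrolyse in part on purification, and carried-over pyridine may slow the hydrogenolysis. The fallback sets out from phenol 26 and uses a protected sulfate. 2,2,2-Trichloroethyl chlorosulfate (Et3N, DMAP, THF) should give the neutral, chromatographable diester 4-[5,7-bis(benzyloxy)-6-methoxy-4-oxo-4H-chromen-2-yl]phenyl 2,2,2-trichloroethyl sulfate F4. Pd/C with HCO2NH4 in MeOH should remove the trichloroethyl group and both benzyl ethers in one operation to give ammonium 4-(5,7-dihydroxy-6-methoxy-4-oxo-4H-chromen-2-yl)phenyl sulfate F5. One equivalent of cold HCl then returns the route at target 32.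

**Further compounds**
F1 | step 12 | (2E)-1-[2,4-bis(benzyloxy)-6-hydroxy-3-methoxyphenyl]-3-{4-[(tert-butyldimethylsilyl)oxy]phenyl}prop-2-en-1-one | O=C(/C=C/c1ccc(O[Si](C)(C)C(C)(C)C)cc1)c1c(O)cc(OCc2ccccc2)c(OC)c1OCc1ccccc1
F2 | step 6 | 1-[2,4-bis(benzyloxy)-6-hydroxy-3-methoxyphenyl]-2-chloroethan-1-iminium chloride | [NH2+]=C(CCl)c1c(O)cc(OCc2ccccc2)c(OC)c1OCc1ccccc1.[Cl-]
F3 | step 6 | 1-[2,4-bis(benzyloxy)-6-hydroxy-3-methoxyphenyl]-2-chloroethan-1-one | O=C(CCl)c1c(O)cc(OCc2ccccc2)c(OC)c1OCc1ccccc1
F4 | step 14 | 4-[5,7-bis(benzyloxy)-6-methoxy-4-oxo-4H-chromen-2-yl]phenyl 2,2,2-trichloroethyl sulfate | COc1c(OCc2ccccc2)cc2oc(-c3ccc(OS(=O)(=O)OCC(Cl)(Cl)Cl)cc3)cc(=O)c2c1OCc1ccccc1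
F5 | step 14 | ammonium 4-(5,7-dihydroxy-6-methoxy-4-oxo-4H-chromen-2-yl)phenyl sulfate | COc1c(O)cc2oc(-c3ccc(OS(=O)(=O)[O-])cc3)cc(=O)c2c1O.[NH4+]
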